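## Structural features

The target 22 is a C2-symmetric dimer. Two 3-hydroxy-3,4-bis(arylmethyl)-γ-butyrolactone units (rings B and B'; O1, C2 carbonyl, C3 carbinol, C4 methine, C5 OCH2) are joined by an aryl–aryl bond between the C5 carbons of the two inner guaiacyl rings A and A', which hang on C4 through the methylene C7. Each C3 carries, through the methylene C7', an outer guaiacyl ring (C and C'), so the molecule holds four free phenols, four aryl methyl ethers, two tertiary alcohols and two lactones. The stereocentres come as two remote, identical pairs: the fully substituted carbinol C3 (R) next to the methine C4 (R), with the two arylmethyl groups trans on the lactone and the hydroxyl cis to the C4 substituent. The biaryl axis has only two ortho substituents and rotates freely, so no axial element needs control. The fragile groups are the electron-rich phenols (oxidation, quinone methide formation) and the α-hydroxy lactone (opened by base); C3 has no hydrogen and C4 is not α to the carbonyl, so neither centre can epimerise by enolisation. The real difficulty is the crowded quaternary carbinol C3 beside C4, which must be built twice with the same absolute sense, every operation running at two sites. The plan exploits the position of C7': it sits on the quaternary C3 and is β to the carbonyl C2, so in the ring-opened carboxamide it is the β-methyl group of an α,α-disubstituted amide, and both C7'–aryl bonds can be made by directed C–H arylation.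

## Logic of the disconnections

22 to 21. The six O–CH2Ph bonds are cut (four phenolic, two on the C3 oxygens). One kind of mask, removable under neutral conditions, keeps the phenols and tertiary alcohols inert until the end. The forward step must cleave two hindered tertiary ethers without touching the lactones or the benzylic C–C bonds.

21 to 19 (through 20). Both lactone O1–C2 bonds are cut and the C5 oxygens are silylated. This turns each lactone carbonyl into the carboxamide that carries the directing group. The forward step asks the C5 hydroxyl to displace a hindered amide nitrogen, so the C5 mask is a silyl ether that the same acid removes, and deprotection and ring closure become one operation.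

19 to 16 and 18. The two C7'–aryl bonds are cut, because C7' is the β-methyl group of an α,α-disubstituted amide. Both outer rings leave as one simple aryl iodide, and 16 has only a methyl group at C3 with all four stereocentres in place. The forward step must be site-selective for the methyl group, stop at monoarylation and run to completion on both arms. In 16 the C3 oxygen is a benzyl ether (no chelating hydroxyl, no acyl migration, removed in the final hydrogenolysis) and the C5 oxygen a silyl ether (so the hydroxyl cannot expel the auxiliary during the arylation).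

18 to 17. The O–benzyl bond is cut; a plain phenol alkylation.

16 to 13 and 14 (through 15). The amide C2–N bonds and the Si–O bonds are cut. The lactone is the natural activated form of the acid, and opening it frees exactly the C5 hydroxyl that needs the silyl group. The forward step needs a strong enough nitrogen nucleophile for a hindered carbonyl, and silylation before the hydroxy amide can close again.

13 to 12. The C3 O–benzyl bonds are cut. Benzylation is placed here because the carboxyl group is tied up in the lactone and no N–H competes. The forward step must alkylate a tertiary alkoxide without opening the lactone.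

12 to 10 (through 11). The lactone O1–C2 bond is cut, C5 goes back to the carboxyl level, and C3–O with C2 is tied into a dioxolanone. This is the form in which the C3 methyl group can be introduced with control. The forward step must reduce free carboxyl groups beside the dioxolanone carbonyl; the freed hydroxyl then transacylates.

10 to 9. The two C3–CH3 bonds (the future C7') are cut. The enolate of the dioxolanone is methylated while the acetal carbon holds the stereochemical memory of C3. This returns C3 to a simple secondary carbinol. The forward step needs attack anti to the tert-butyl group in the presence of a carboxylate.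

9 to 8 to 7. The acetal C–O bonds and then the four ester bonds are cut, which leads back to a simple tetraester. The forward steps need the cis acetal and a hydrolysis that leaves C4 alone.

7 to 5 and 6. The two C4–C7 bonds are cut. C7 is benzylic and becomes the electrophile; C4 is α to the ester that becomes C5 and becomes the enolate. 6 supplies C2 to C5 and the C3 oxygen in the right absolute configuration, so the chiral pieces are separated from the whole biaryl core. The forward step needs anti alkylation at both sites.

5 to 4 to 3 to 2 to 1. The C–Br bonds, the carbinol oxidation level and the O–benzyl bonds are adjusted, and then the aryl–aryl bond between the two C5 carbons is cut, which divides 2 into two molecules of 1. Oxidative phenol coupling of two molecules of 1 gives the symmetrical biaryl, with the regiochemistry fixed by the blocked para and one blocked ortho position. The forward step must stop at the dimer.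

## Other disconnections considered

Alternative 1: The ring oxygen O1 is taken out from between C2 and C5 and the C3 substituents are removed, which leads back to the achiral bis-cyclobutanone A1. In the forward direction Sc(OTf)3, a chiral N,N'-dioxide ligand and a peracid would effect a double Baeyer–Villiger oxidation. One of the two enantiotopic CH2 groups of each ring migrates, giving the bis-lactone A2 with both C4 centres.
- In its favour: the step is catalytic, starts from a symmetric achiral substrate and sets both C4 centres at once. Because it runs twice, a wrong-sense event at one site ends in the meso-type diastereomer and not the enantiomer, so the enantiomeric purity of A2 should exceed the single-site selectivity.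
- Against it here: A2 has nothing at C3. The hydroxyl and the outer arylmethyl group would need two successive lactone enolate reactions at each site (hydroxylation, protection, alkylation anti to the C4 substituent), so the quaternary carbinol rests on substrate control. The peracid also meets electron-rich dialkoxyarenes, and selection between enantiotopic groups is expected to be less sharp for a flexible arylmethyl substituent than for an aryl one.
- Comparison: the alternative sets C4 by catalyst and C3 by relay, whereas the chosen plan draws both from 6 and the acetal. The Criegee migration is better understood and arguably less demanding than two palladium C–H activations. A1 should be reachable in about as many steps as 5, and the total could be a step or two shorter. On catalyst economy and on length up to the C4 centres the alternative is the better; on the security of the C3 configuration the chosen plan is the better.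

Alternative 2: The C4–C5 bond is cut with C5 disguised as a vinyl group, leading from the bis-diol A5 back to the bis(epoxy alcohol) A4 and further to the bis(allylic alcohol) A3. In the forward direction CH2=CHMgBr with catalytic CuI would open each epoxide of A4 at the secondary carbon C4 with inversion, releasing the C3 tertiary alcohol.
- In its favour: one asymmetric epoxidation (A3 to A4) fixes C3 and, through the inversion, C4. The outer rings are present from the start, and neither a directing group nor AgOAc is needed. On stereochemical economy and on reagent cost this is the equal or the better of the chosen plan.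
- Against it here: A3 must have the C4 chain cis to the hydroxymethyl group, the substitution pattern that the Ti(OiPr)4–tartrate epoxidation is expected to handle least well. The organocopper reagent must attack a secondary carbon next to a fully substituted one, so Payne rearrangement and attack at the primary carbon become competitors. After the key step the vinyl group must be cleaved oxidatively next to electron-rich arenes, and the two primary hydroxyls at C2 and C5 must be told apart or the lactone closes with its carbonyl on the wrong carbon.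
- Comparison: structurally the alternative is elegant, since no stereocentre comes from the chiral pool. Its regioselectivity risk is of the same order as the site-selectivity risk of the C–H arylation. About five or six operations would follow its key step against two here, so it is likely longer overall.

Alternative 3: The C3–O bond is cut, together with a C7'–O bond that a later reduction removes, leading back to the (E)-bis(allylic alcohol) A6. In the forward direction Ti(OiPr)4, a dialkyl tartrate and tert-butyl hydroperoxide would epoxidise both 2-substituted cinnamyl alcohol units to the bis(epoxy alcohol) A7, with reagent control at C3.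
- In its favour: this is among the most dependable asymmetric reactions, and (E)-2-substituted cinnamyl alcohols are a good substrate class. The outer rings come from an aldehyde by olefination, and Ti(OiPr)4 is cheap. In certainty of the C3 configuration and in avoiding stoichiometric AgOAc it is the equal or the better of the chosen plan.
- Against it here: C4 must be set beforehand and sits next to the alkene, so each epoxidation may be matched or mismatched. A7 is a p-alkoxyphenyl epoxide, prone to benzylic ionisation and Meinwald rearrangement under Lewis acid. Afterwards the primary carbinol must be oxidised to the carboxyl level beside electron-rich arenes, the silyl ether removed, the lactone closed and the C7'–O bond cleaved reductively, although that last step could share the final hydrogenolysis.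
- Comparison: both plans fix C3 with high confidence, by reagent control there and by acetal memory here. The alternative passes through a more fragile intermediate and needs about four operations after its key step against two, plus separate control of C4, so it is expected to be somewhat longer.

Key step: step 13

Remark on the chemistry: the biaryl axis, flanked by only two ortho oxygen substituents, is taken to rotate freely in 22 and in every intermediate, so no axial descriptor is assigned. The configurations of 6, 16 and 19 are mutually consistent and lead to (3R,4R) in both halves of 22.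

## Route

Step 1
Reactants: 1 vanillin (two molecules, 2 equiv)
Product: 2 divanillin (6,6'-dihydroxy-5,5'-dimethoxybiphenyl-3,3'-dicarbaldehyde)
Conditions: 1 (2 equiv), Na2S2O8 (1.1 equiv), FeSO4·7H2O (cat.), H2O, 50 °C
Reagents that add atoms: vanillin (the second molecule of 1 that is coupled), COc1cc(C=O)ccc1O
Why: Oxidative phenol homocoupling in which two molecules of 1 are joined through their phenoxyl radicals; the para position is blocked by the formyl group and one ortho position by methoxy, so C–C coupling should occur at the free ortho carbon C5, and the dimer precipitates from water, which protects it from further oxidation.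

Step 2
Reactants: 2 divanillin
Product: 3 6,6'-bis(benzyloxy)-5,5'-dimethoxybiphenyl-3,3'-dicarbaldehyde
Conditions: BnBr (2.6 equiv), K2CO3, DMF, 60 °C
Reagents that add atoms: benzyl bromide, BrCc1ccccc1
Why: Williamson ether synthesis on the two phenoxides; the aldehydes are inert and the reactive benzylic halide overcomes the hindrance next to the biaryl bond.

Step 3
Reactants: 3 6,6'-bis(benzyloxy)-5,5'-dimethoxybiphenyl-3,3'-dicarbaldehyde
Product: 4 [6,6'-bis(benzyloxy)-5,5'-dimethoxybiphenyl-3,3'-diyl]dimethanol
Conditions: NaBH4, THF–MeOH, 0 °C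
Reagents that add atoms: none
Why: Borohydride reduction of aryl aldehydes; nothing else in the molecule is reducible under these conditions.

Step 4
Reactants: 4 [6,6'-bis(benzyloxy)-5,5'-dimethoxybiphenyl-3,3'-diyl]dimethanol
Product: 5 2,2'-bis(benzyloxy)-5,5'-bis(bromomethyl)-3,3'-dimethoxybiphenyl
Conditions: PBr3 (0.8 equiv), CH2Cl2, 0 °C; used crude
Reagents that add atoms: phosphorus tribromide, BrP(Br)Br
Why: Conversion of benzylic alcohols to bromides through the phosphite ester; the electron-rich bromide ionises easily, so it is made cold and used at once.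

Step 5
Reactants: 5 2,2'-bis(benzyloxy)-5,5'-bis(bromomethyl)-3,3'-dimethoxybiphenyl; 6 diisopropyl (R)-malate
Product: 7 tetraisopropyl (2R,2'R,3S,3'S)-3,3'-{[6,6'-bis(benzyloxy)-5,5'-dimethoxybiphenyl-3,3'-diyl]bis(methylene)}bis(2-hydroxybutanedioate)
Conditions: 6 (3 equiv), LiN(SiMe3)2 (6.2 equiv), THF, −78 → −20 °C; then 5, −78 → 0 °C; 1 M HCl
Reagents that add atoms: none
Why: Twofold Fráter–Seebach alkylation: each malate forms an alkoxide–enolate dianion held in a six-membered lithium chelate, and the benzylic bromide approaches the enolate face opposite the ester group on the carbinol carbon, setting the new centre (S, the future C4) anti to the C2 oxygen. The bulky isopropyl esters are chosen to sharpen this facial bias and to suppress self-condensation.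

Step 6
Reactants: 7 tetraisopropyl ester
Product: 8 (2R,2'R,3S,3'S)-3,3'-{[6,6'-bis(benzyloxy)-5,5'-dimethoxybiphenyl-3,3'-diyl]bis(methylene)}bis(2-hydroxybutanedioic acid)
Conditions: LiOH (12 equiv), THF–H2O, rt → 40 °C; 1 M HCl to pH 2
Reagents that add atoms: lithium hydroxide, [Li+].[OH-] (the hydroxide oxygen ends up in each carboxyl group)
Why: Ester saponification; once the carboxylates form, the α-hydrogen at the future C4 is no longer acidic, so the centre should hold.

Step 7
Reactants: 8 tetracarboxylic acid
Product: 9 (2S,2'S)-3,3'-[6,6'-bis(benzyloxy)-5,5'-dimethoxybiphenyl-3,3'-diyl]bis{2-[(2R,4R)-2-tert-butyl-5-oxo-1,3-dioxolan-4-yl]propanoic acid} (cis-dioxolanones)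
Conditions: tBuCHO (6 equiv), TsOH·H2O (cat.), H2SO4 (cat.), pentane–CH2Cl2, reflux, Dean–Stark
Reagents that add atoms: pivalaldehyde, CC(C)(C)C=O
Why: Acid-catalysed acetalisation of each α-hydroxy acid to the five-membered dioxolanone, the first half of a self-regeneration of stereocentres; the cis acetal (tert-butyl cis to the side chain) is favoured under equilibrating conditions, so the carbinol centre sets the new acetal centre, and 9 is purified to the cis isomer because the next step reads its configuration.

Step 8
Reactants: 9 bis(cis-dioxolanone) diacid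
Product: 10 (2S,2'S)-3,3'-[6,6'-bis(benzyloxy)-5,5'-dimethoxybiphenyl-3,3'-diyl]bis{2-[(2R,4R)-2-tert-butyl-4-methyl-5-oxo-1,3-dioxolan-4-yl]propanoic acid}
Conditions: LiN(SiMe3)2 (4.6 equiv), THF, −78 °C; MeI (6 equiv), −78 → −30 °C; 1 M HCl
Reagents that add atoms: iodomethane, CI
Why: Enolate alkylation under the self-regeneration-of-stereocentres principle: two equivalents of base per arm give the carboxylate and the dioxolanone enolate, and iodomethane attacks the trigonal carbon anti to the tert-butyl group, so methyl takes the place of the former hydrogen and the quaternary C3 (R) is set by the acetal centre.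

Step 9
Reactants: 10 methylated bis(dioxolanone) diacid
Product: 12 (3R,3'R,4R,4'R)-4,4'-{[6,6'-bis(benzyloxy)-5,5'-dimethoxybiphenyl-3,3'-diyl]bis(methylene)}bis(3-hydroxy-3-methyloxolan-2-one), via bis(hydroxymethyl) dioxolanone 11 (not isolated)
Conditions: BH3·SMe2 (6 equiv), THF, 0 °C → rt; MeOH; then TsOH·H2O (cat.), CH2Cl2, rt
Reagents that add atoms: none
Why: Borane reduces free carboxylic acids through acyloxyboranes much faster than the dioxolanone ester; the new C5 hydroxyl then attacks the dioxolanone carbonyl under acid (5-exo-trig transacylation) and pivalaldehyde is expelled, with no stereocentre touched.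

Step 10
Reactants: 12 bis(α-hydroxy-α-methyl lactone)
Product: 13 (3R,3'R,4R,4'R)-4,4'-{[6,6'-bis(benzyloxy)-5,5'-dimethoxybiphenyl-3,3'-diyl]bis(methylene)}bis[3-(benzyloxy)-3-methyloxolan-2-one]
Conditions: NaH (3 equiv), BnBr (4 equiv), Bu4NI (cat.), DMF, 0 °C → rt
Reagents that add atoms: benzyl bromide, BrCc1ccccc1
Why: Williamson benzylation of the tertiary alkoxides with iodide catalysis; the lactone has no α-hydrogen and C4 is not acidic, so no epimerisation path exists.

Step 11
Reactants: 13 bis(benzyloxy lactone); 14 8-aminoquinoline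
Product: 16 (2R,2'R,3R,3'R)-4,4'-[6,6'-bis(benzyloxy)-5,5'-dimethoxybiphenyl-3,3'-diyl]bis[2-(benzyloxy)-3-{[tert-butyl(dimethyl)silyl]oxymethyl}-2-methyl-N-(quinolin-8-yl)butanamide], via bis(hydroxy amide) 15 (not isolated)
Conditions: 14 (6 equiv), AlMe3 (6 equiv), ClCH2CH2Cl, 0 °C → rt, then 13, 70 °C; aq. potassium sodium tartrate; crude 15, TBSCl (4 equiv), imidazole, DMF, rt
Reagents that add atoms: tert-butyldimethylsilyl chloride, CC(C)(C)[Si](C)(C)Cl
Why: Weinreb-type aminolysis: the dimethylaluminium amide of 14 adds to the lactone carbonyl and the aluminium alkoxide chelate holds the ring open; the crude γ-hydroxy amide is silylated at once on its only free hydroxyl so that it cannot close back to 13.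

Step 12
Reactants: 17 4-iodo-2-methoxyphenol
Product: 18 1-(benzyloxy)-4-iodo-2-methoxybenzene
Conditions: BnBr (1.1 equiv), K2CO3, acetone, reflux
Reagents that add atoms: benzyl bromide, BrCc1ccccc1
Why: Williamson ether synthesis on a phenol; the aryl iodide is untouched.

Step 13
Reactants: 16 bis(silyloxy amide); 18 1-(benzyloxy)-4-iodo-2-methoxybenzene
Product: 19 (2R,2'R,3R,3'R)-4,4'-[6,6'-bis(benzyloxy)-5,5'-dimethoxybiphenyl-3,3'-diyl]bis[2-(benzyloxy)-2-{[4-(benzyloxy)-3-methoxyphenyl]methyl}-3-{[tert-butyl(dimethyl)silyl]oxymethyl}-N-(quinolin-8-yl)butanamide]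
Conditions: 18 (5 equiv), Pd(OAc)2 (20 mol %), AgOAc (4.4 equiv), toluene, 110 °C, sealed tube
Reagents that add atoms: none
Why: Each deprotonated amide nitrogen and its quinoline nitrogen bind divalent palladium, and acetate-assisted concerted metalation–deprotonation of a C–H bond of the C3 methyl group gives a five-membered palladacycle. Oxidative addition of 18 leads to an aryl alkyl complex of tetravalent palladium, reductive elimination forms the C7'–aryl bond, and AgOAc takes up the iodide and returns Pd(OAc)2 while the amide is reprotonated. The closest known reaction type is the 8-aminoquinoline-directed β-C(sp3)–H arylation of methyl groups on α-quaternary carboxamides, O-protected α-hydroxy amides included, with electron-rich aryl iodides. No ring is closed in the product (the palladacycle is transient) and no stereocentre is formed; C3 has no hydrogen and C4 is not enolisable in an amide with a quaternary α-carbon, so both configurations should pass unchanged. The step needs site selectivity for the methyl group: the only other β-hydrogen is the hindered tertiary C4–H, and the C5, C7 and OCH2Ph hydrogens are γ and would need six-membered palladacycles, so the kinetic preference for a five-membered ring and a primary C–H bond should decide. It also needs monoarylation, which the substrate secures because the new C7' methylene is wedged between the quaternary C3 and the aryl ring, so a second palladation there should be much slower; the excess of 18 is kept moderate for the same reason. β-Alkoxide elimination of the C3 benzyloxy group is not expected, because the C3–O bond is exocyclic to the rigid palladacycle and cannot lie syn-coplanar with the C–Pd bond. The two arms are far apart and should react independently, so the reaction is run until the monoarylated material is consumed.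

Step 14
Reactants: 19 doubly arylated bis(silyloxy amide)
Product: 21 (3R,3'R,4R,4'R)-4,4'-{[6,6'-bis(benzyloxy)-5,5'-dimethoxybiphenyl-3,3'-diyl]bis(methylene)}bis(3-(benzyloxy)-3-{[4-(benzyloxy)-3-methoxyphenyl]methyl}oxolan-2-one), via desilylated bis(hydroxy amide) 20 (not isolated)
Conditions: TsOH·H2O (5 equiv), MeOH–CH2Cl2, rt; then solvent switch to toluene, 90 °C
Reagents that add atoms: none
Why: Acid-catalysed methanolysis of the primary silyl ethers, then intramolecular acyl substitution (5-exo-trig) in which the C5 hydroxyl attacks the protonated amide and 8-aminoquinoline leaves as its ammonium salt; the geminal substitution at C3 favours closure (Thorpe–Ingold effect), and the aryl and α-carbonyl tertiary benzyl ethers should not ionise under sulfonic acid.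

Step 15
Reactants: 21 hexabenzyl bis-lactone
Product: 22 bis-5,5-nortrachelogenin
Conditions: H2 (1 atm), 10% Pd/C, EtOAc–MeOH, rt
Reagents that add atoms: none
Why: Hydrogenolysis of six benzyl ethers; the C3 oxygen is homobenzylic to the aryl rings of the skeleton, so only the O–CH2Ph bonds are benzylic C–O bonds, and the lactones and the four stereocentres are not affected.

## Compound list

1 | vanillin (4-hydroxy-3-methoxybenzaldehyde) | COc1cc(C=O)ccc1O | starting material
2 | divanillin (6,6'-dihydroxy-5,5'-dimethoxybiphenyl-3,3'-dicarbaldehyde) | COc1cc(C=O)cc(-c2cc(C=O)cc(OC)c2O)c1O | intermediate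
3 | 6,6'-bis(benzyloxy)-5,5'-dimethoxybiphenyl-3,3'-dicarbaldehyde | COc1cc(C=O)cc(-c2cc(C=O)cc(OC)c2OCc2ccccc2)c1OCc1ccccc1 | intermediate
4 | [6,6'-bis(benzyloxy)-5,5'-dimethoxybiphenyl-3,3'-diyl]dimethanol | COc1cc(CO)cc(-c2cc(CO)cc(OC)c2OCc2ccccc2)c1OCc1ccccc1 | intermediate
5 | 2,2'-bis(benzyloxy)-5,5'-bis(bromomethyl)-3,3'-dimethoxybiphenyl | COc1cc(CBr)cc(-c2cc(CBr)cc(OC)c2OCc2ccccc2)c1OCc1ccccc1 | intermediate
6 | diisopropyl (R)-malate (dipropan-2-yl (2R)-2-hydroxybutanedioate) | CC(C)OC(=O)C[C@@H](O)C(=O)OC(C)C | starting material
7 | tetraisopropyl (2R,2'R,3S,3'S)-3,3'-{[6,6'-bis(benzyloxy)-5,5'-dimethoxybiphenyl-3,3'-diyl]bis(methylene)}bis(2-hydroxybutanedioate) | COc1cc(C[C@H](C(=O)OC(C)C)[C@@H](O)C(=O)OC(C)C)cc(-c2cc(C[C@H](C(=O)OC(C)C)[C@@H](O)C(=O)OC(C)C)cc(OC)c2OCc2ccccc2)c1OCc1ccccc1 | intermediate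
8 | (2R,2'R,3S,3'S)-3,3'-{[6,6'-bis(benzyloxy)-5,5'-dimethoxybiphenyl-3,3'-diyl]bis(methylene)}bis(2-hydroxybutanedioic acid) | COc1cc(C[C@H](C(=O)O)[C@@H](O)C(=O)O)cc(-c2cc(C[C@H](C(=O)O)[C@@H](O)C(=O)O)cc(OC)c2OCc2ccccc2)c1OCc1ccccc1 | intermediate
9 | (2S,2'S)-3,3'-[6,6'-bis(benzyloxy)-5,5'-dimethoxybiphenyl-3,3'-diyl]bis{2-[(2R,4R)-2-tert-butyl-5-oxo-1,3-dioxolan-4-yl]propanoic acid}, tert-butyl cis to the side chain | COc1cc(C[C@H](C(=O)O)[C@@H]2C(=O)O[C@H](C(C)(C)C)O2)cc(-c2cc(C[C@H](C(=O)O)[C@@H]3C(=O)O[C@H](C(C)(C)C)O3)cc(OC)c2OCc2ccccc2)c1OCc1ccccc1 | intermediate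
10 | (2S,2'S)-3,3'-[6,6'-bis(benzyloxy)-5,5'-dimethoxybiphenyl-3,3'-diyl]bis{2-[(2R,4R)-2-tert-butyl-4-methyl-5-oxo-1,3-dioxolan-4-yl]propanoic acid} | COc1cc(C[C@H](C(=O)O)[C@]2(C)C(=O)O[C@H](C(C)(C)C)O2)cc(-c2cc(C[C@H](C(=O)O)[C@]3(C)C(=O)O[C@H](C(C)(C)C)O3)cc(OC)c2OCc2ccccc2)c1OCc1ccccc1 | intermediate
11 | bis(hydroxymethyl) dioxolanone: 10 with both CO2H groups reduced to CH2OH, configurations unchanged | COc1cc(C[C@H](CO)[C@]2(C)C(=O)O[C@H](C(C)(C)C)O2)cc(-c2cc(C[C@H](CO)[C@]3(C)C(=O)O[C@H](C(C)(C)C)O3)cc(OC)c2OCc2ccccc2)c1OCc1ccccc1 | intermediate (not isolated)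
12 | (3R,3'R,4R,4'R)-4,4'-{[6,6'-bis(benzyloxy)-5,5'-dimethoxybiphenyl-3,3'-diyl]bis(methylene)}bis(3-hydroxy-3-methyloxolan-2-one) | COc1cc(C[C@@H]2COC(=O)[C@]2(C)O)cc(-c2cc(C[C@@H]3COC(=O)[C@]3(C)O)cc(OC)c2OCc2ccccc2)c1OCc1ccccc1 | intermediate
13 | (3R,3'R,4R,4'R)-4,4'-{[6,6'-bis(benzyloxy)-5,5'-dimethoxybiphenyl-3,3'-diyl]bis(methylene)}bis[3-(benzyloxy)-3-methyloxolan-2-one] | COc1cc(C[C@@H]2COC(=O)[C@]2(C)OCc2ccccc2)cc(-c2cc(C[C@@H]3COC(=O)[C@]3(C)OCc3ccccc3)cc(OC)c2OCc2ccccc2)c1OCc1ccccc1 | intermediate
14 | 8-aminoquinoline (quinolin-8-amine) | Nc1cccc2cccnc12 | starting material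
15 | (2R,2'R,3R,3'R)-4,4'-[6,6'-bis(benzyloxy)-5,5'-dimethoxybiphenyl-3,3'-diyl]bis[2-(benzyloxy)-3-(hydroxymethyl)-2-methyl-N-(quinolin-8-yl)butanamide] | COc1cc(C[C@H](CO)[C@@](C)(OCc2ccccc2)C(=O)Nc2cccc3cccnc23)cc(-c2cc(C[C@H](CO)[C@@](C)(OCc3ccccc3)C(=O)Nc3cccc4cccnc34)cc(OC)c2OCc2ccccc2)c1OCc1ccccc1 | intermediate (not isolated)
16 | (2R,2'R,3R,3'R)-4,4'-[6,6'-bis(benzyloxy)-5,5'-dimethoxybiphenyl-3,3'-diyl]bis[2-(benzyloxy)-3-{[tert-butyl(dimethyl)silyl]oxymethyl}-2-methyl-N-(quinolin-8-yl)butanamide] | COc1cc(C[C@H](CO[Si](C)(C)C(C)(C)C)[C@@](C)(OCc2ccccc2)C(=O)Nc2cccc3cccnc23)cc(-c2cc(C[C@H](CO[Si](C)(C)C(C)(C)C)[C@@](C)(OCc3ccccc3)C(=O)Nc3cccc4cccnc34)cc(OC)c2OCc2ccccc2)c1OCc1ccccc1 | intermediate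
17 | 4-iodo-2-methoxyphenol | COc1cc(I)ccc1O | starting material
18 | 1-(benzyloxy)-4-iodo-2-methoxybenzene | COc1cc(I)ccc1OCc1ccccc1 | intermediate
19 | (2R,2'R,3R,3'R)-4,4'-[6,6'-bis(benzyloxy)-5,5'-dimethoxybiphenyl-3,3'-diyl]bis[2-(benzyloxy)-2-{[4-(benzyloxy)-3-methoxyphenyl]methyl}-3-{[tert-butyl(dimethyl)silyl]oxymethyl}-N-(quinolin-8-yl)butanamide] | COc1cc(C[C@H](CO[Si](C)(C)C(C)(C)C)[C@@](Cc2ccc(OCc3ccccc3)c(OC)c2)(OCc2ccccc2)C(=O)Nc2cccc3cccnc23)cc(-c2cc(C[C@H](CO[Si](C)(C)C(C)(C)C)[C@@](Cc3ccc(OCc4ccccc4)c(OC)c3)(OCc3ccccc3)C(=O)Nc3cccc4cccnc34)cc(OC)c2OCc2ccccc2)c1OCc1ccccc1 | intermediate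
20 | bis(hydroxy amide): 19 with both silyl ethers cleaved to CH2OH | COc1cc(C[C@H](CO)[C@@](Cc2ccc(OCc3ccccc3)c(OC)c2)(OCc2ccccc2)C(=O)Nc2cccc3cccnc23)cc(-c2cc(C[C@H](CO)[C@@](Cc3ccc(OCc4ccccc4)c(OC)c3)(OCc3ccccc3)C(=O)Nc3cccc4cccnc34)cc(OC)c2OCc2ccccc2)c1OCc1ccccc1 | intermediate (not isolated)
21 | (3R,3'R,4R,4'R)-4,4'-{[6,6'-bis(benzyloxy)-5,5'-dimethoxybiphenyl-3,3'-diyl]bis(methylene)}bis(3-(benzyloxy)-3-{[4-(benzyloxy)-3-methoxyphenyl]methyl}oxolan-2-one) | COc1cc(C[C@@H]2COC(=O)[C@@]2(OCc2ccccc2)Cc2ccc(OCc3ccccc3)c(OC)c2)cc(-c2cc(C[C@@H]3COC(=O)[C@@]3(OCc3ccccc3)Cc3ccc(OCc4ccccc4)c(OC)c3)cc(OC)c2OCc2ccccc2)c1OCc1ccccc1 | intermediate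
22 | bis-5,5-nortrachelogenin, (3R,3'R,4R,4'R)-4,4'-{[6,6'-dihydroxy-5,5'-dimethoxybiphenyl-3,3'-diyl]bis(methylene)}bis{3-hydroxy-3-[(4-hydroxy-3-methoxyphenyl)methyl]oxolan-2-one} | COc1cc(C[C@]2(O)C(=O)OC[C@H]2Cc2cc(OC)c(O)c(-c3cc(C[C@@H]4COC(=O)[C@@]4(O)Cc4ccc(O)c(OC)c4)cc(OC)c3O)c2)ccc1O | target

## Step count and least certain steps

Total: 15 steps. Longest linear sequence: 14 steps (steps 1 to 11 and 13 to 15); step 12 is a one-step branch to 18.

**Step 13 (key step).** Three processes may go wrong.
- Incomplete twofold conversion: each palladation takes place at a methyl group buried between a quaternary centre and a branched chain, and the catalyst may deactivate before the second arm has reacted.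
- Over-arylation at the new benzylic methylene if the aryl iodide is in large excess.
- Loss of a silyl group to the acetic acid set free, after which the C5 hydroxyl would lactonise and expel the directing group before arylation.

The fallback uses established enolate chemistry in place of C–H activation. It sets out from 9 and comes back at 22. PBr3 converts commercial 4-(benzyloxy)-3-methoxybenzyl alcohol into 4-(benzyloxy)-3-methoxybenzyl bromide F1. The tetraanion of 9 (LiN(SiMe3)2, THF, −78 °C) is alkylated with F1 anti to the tert-butyl groups to give the bis(arylmethyl) dioxolanone diacid F2. BH3·SMe2 reduces the carboxyl groups to the bis(hydroxymethyl) dioxolanone F3, which closes under TsOH to the tetra-O-benzyl bis-lactone F4 with free tertiary hydroxyls. Hydrogenolysis of F4 over Pd/C gives 22.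

**Step 11.** The lactone carbonyl is flanked by the quaternary C3 and the nucleophile is an aromatic amine, so the opening may be sluggish, and the γ-hydroxy amide may close back to 13 during work-up before it is silylated. The fallback sets out from 13 and comes back at 16. LiOH in THF–H2O opens both lactones to the dilithium bis(hydroxy carboxylate) F5, which is not acidified but dried and treated with TBSCl and imidazole to give the bis(silyl ether silyl ester) F6. K2CO3 in aqueous MeOH cleaves only the silyl esters to the bis(silyloxy acid) F7. Under neutral conditions 1-chloro-N,N,2-trimethylprop-1-en-1-amine converts this into the bis(acid chloride) F8, which is coupled with 14 in the presence of pyridine to give 16.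

**Step 5.** Erosion of diastereoselectivity is compounded over two sites, since any syn event gives a diastereomer of similar polarity; incomplete second alkylation and some O-alkylation may add to it. The fallback builds the halves first and forms the biaryl bond afterwards; it sets out from 6 and comes back at 7. Commercial 5-bromovanillin is benzylated to 4-(benzyloxy)-3-bromo-5-methoxybenzaldehyde F9, reduced with NaBH4 to the benzylic alcohol F10 and converted with PBr3 to the benzylic bromide F11. The dianion of 6 is alkylated with F11 to give the single-site adduct F12, from which the minor diastereomer is removed at this simpler stage. A nickel-mediated reductive homocoupling of the aryl bromide (NiCl2(PPh3)2, Zn, Et4NI, THF, 50 °C) then joins two molecules of F12 to give 7.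

**Step 14.** Desilylation should be easy, but the ring closure may stall because the hydroxyl must attack a carbonyl shielded by the quaternary C3 and the amide is a poor electrophile; prolonged heating in acid could then begin to cleave benzyl ethers. The fallback activates the amide nitrogen; it sets out from 19 and comes back at 21. Boc2O and DMAP in MeCN at 60 °C give the N-Boc bis-amide F13, whose twisted amide is far more electrophilic. Bu4NF in THF then frees the C5 alkoxide, which closes onto the acyl carbon and expels tert-butyl quinolin-8-ylcarbamate to give 21.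

## Further compounds

F1 | step 13 | 4-(benzyloxy)-3-methoxybenzyl bromide | COc1cc(CBr)ccc1OCc1ccccc1
F2 | step 13 | bis(arylmethyl) dioxolanone diacid: 10 with 4-(benzyloxy)-3-methoxybenzyl in place of each methyl group | COc1cc(C[C@H](C(=O)O)[C@]2(Cc3ccc(OCc4ccccc4)c(OC)c3)C(=O)O[C@H](C(C)(C)C)O2)cc(-c2cc(C[C@H](C(=O)O)[C@]3(Cc4ccc(OCc5ccccc5)c(OC)c4)C(=O)O[C@H](C(C)(C)C)O3)cc(OC)c2OCc2ccccc2)c1OCc1ccccc1
F3 | step 13 | bis(hydroxymethyl) dioxolanone: F2 with both CO2H groups reduced to CH2OH | COc1cc(C[C@H](CO)[C@]2(Cc3ccc(OCc4ccccc4)c(OC)c3)C(=O)O[C@H](C(C)(C)C)O2)cc(-c2cc(C[C@H](CO)[C@]3(Cc4ccc(OCc5ccccc5)c(OC)c4)C(=O)O[C@H](C(C)(C)C)O3)cc(OC)c2OCc2ccccc2)c1OCc1ccccc1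
F4 | step 13 | (3R,3'R,4R,4'R)-4,4'-{[6,6'-bis(benzyloxy)-5,5'-dimethoxybiphenyl-3,3'-diyl]bis(methylene)}bis(3-{[4-(benzyloxy)-3-methoxyphenyl]methyl}-3-hydroxyoxolan-2-one) | COc1cc(C[C@@H]2COC(=O)[C@@]2(O)Cc2ccc(OCc3ccccc3)c(OC)c2)cc(-c2cc(C[C@@H]3COC(=O)[C@@]3(O)Cc3ccc(OCc4ccccc4)c(OC)c3)cc(OC)c2OCc2ccccc2)c1OCc1ccccc1
F5 | step 11 | dilithium (2R,2'R,3R,3'R)-4,4'-[6,6'-bis(benzyloxy)-5,5'-dimethoxybiphenyl-3,3'-diyl]bis[2-(benzyloxy)-3-(hydroxymethyl)-2-methylbutanoate] | [Li+].[Li+].COc1cc(C[C@H](CO)[C@@](C)(OCc2ccccc2)C(=O)[O-])cc(-c2cc(C[C@H](CO)[C@@](C)(OCc3ccccc3)C(=O)[O-])cc(OC)c2OCc2ccccc2)c1OCc1ccccc1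
F6 | step 11 | bis(silyl ether silyl ester): F5 with both hydroxyls and both carboxylates tert-butyldimethylsilylated | COc1cc(C[C@H](CO[Si](C)(C)C(C)(C)C)[C@@](C)(OCc2ccccc2)C(=O)O[Si](C)(C)C(C)(C)C)cc(-c2cc(C[C@H](CO[Si](C)(C)C(C)(C)C)[C@@](C)(OCc3ccccc3)C(=O)O[Si](C)(C)C(C)(C)C)cc(OC)c2OCc2ccccc2)c1OCc1ccccc1
F7 | step 11 | (2R,2'R,3R,3'R)-4,4'-[6,6'-bis(benzyloxy)-5,5'-dimethoxybiphenyl-3,3'-diyl]bis[2-(benzyloxy)-3-{[tert-butyl(dimethyl)silyl]oxymethyl}-2-methylbutanoic acid] | COc1cc(C[C@H](CO[Si](C)(C)C(C)(C)C)[C@@](C)(OCc2ccccc2)C(=O)O)cc(-c2cc(C[C@H](CO[Si](C)(C)C(C)(C)C)[C@@](C)(OCc3ccccc3)C(=O)O)cc(OC)c2OCc2ccccc2)c1OCc1ccccc1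
F8 | step 11 | bis(acid chloride): F7 with both CO2H groups converted to COCl | COc1cc(C[C@H](CO[Si](C)(C)C(C)(C)C)[C@@](C)(OCc2ccccc2)C(=O)Cl)cc(-c2cc(C[C@H](CO[Si](C)(C)C(C)(C)C)[C@@](C)(OCc3ccccc3)C(=O)Cl)cc(OC)c2OCc2ccccc2)c1OCc1ccccc1
F9 | step 5 | 4-(benzyloxy)-3-bromo-5-methoxybenzaldehyde | COc1cc(C=O)cc(Br)c1OCc1ccccc1
F10 | step 5 | [4-(benzyloxy)-3-bromo-5-methoxyphenyl]methanol | COc1cc(CO)cc(Br)c1OCc1ccccc1
F11 | step 5 | 2-(benzyloxy)-1-bromo-5-(bromomethyl)-3-methoxybenzene | COc1cc(CBr)cc(Br)c1OCc1ccccc1
F12 | step 5 | diisopropyl (2R,3S)-3-{[4-(benzyloxy)-3-bromo-5-methoxyphenyl]methyl}-2-hydroxybutanedioate | COc1cc(C[C@H](C(=O)OC(C)C)[C@@H](O)C(=O)OC(C)C)cc(Br)c1OCc1ccccc1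
F13 | step 14 | N-Boc bis-amide: 19 with a tert-butoxycarbonyl group on each amide nitrogen | COc1cc(C[C@H](CO[Si](C)(C)C(C)(C)C)[C@@](Cc2ccc(OCc3ccccc3)c(OC)c2)(OCc2ccccc2)C(=O)N(C(=O)OC(C)(C)C)c2cccc3cccnc23)cc(-c2cc(C[C@H](CO[Si](C)(C)C(C)(C)C)[C@@](Cc3ccc(OCc4ccccc4)c(OC)c3)(OCc3ccccc3)C(=O)N(C(=O)OC(C)(C)C)c3cccc4cccnc34)cc(OC)c2OCc2ccccc2)c1OCc1ccccc1
A1 | alternative 1 | 3,3'-{[6,6'-bis(benzyloxy)-5,5'-dimethoxybiphenyl-3,3'-diyl]bis(methylene)}di(cyclobutan-1-one) | COc1cc(CC2CC(=O)C2)cc(-c2cc(CC3CC(=O)C3)cc(OC)c2OCc2ccccc2)c1OCc1ccccc1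
A2 | alternative 1 | (4S,4'S)-4,4'-{[6,6'-bis(benzyloxy)-5,5'-dimethoxybiphenyl-3,3'-diyl]bis(methylene)}bis(oxolan-2-one) | COc1cc(C[C@@H]2COC(=O)C2)cc(-c2cc(C[C@@H]3COC(=O)C3)cc(OC)c2OCc2ccccc2)c1OCc1ccccc1
A3 | alternative 2 | bis(allylic alcohol) with the hydroxymethyl group cis to the biaryl-bearing chain (Z at each alkene) | COc1cc(C/C=C(\CO)Cc2ccc(OCc3ccccc3)c(OC)c2)cc(-c2cc(C/C=C(\CO)Cc3ccc(OCc4ccccc4)c(OC)c3)cc(OC)c2OCc2ccccc2)c1OCc1ccccc1
A4 | alternative 2 | bis(2,3-epoxy alcohol) derived from A3 | COc1cc(C[C@H]2O[C@]2(CO)Cc2ccc(OCc3ccccc3)c(OC)c2)cc(-c2cc(C[C@H]3O[C@]3(CO)Cc3ccc(OCc4ccccc4)c(OC)c3)cc(OC)c2OCc2ccccc2)c1OCc1ccccc1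
A5 | alternative 2 | bis(1,2-diol) with a vinyl group at C4 | COc1cc(C[C@H](C=C)[C@@](O)(CO)Cc2ccc(OCc3ccccc3)c(OC)c2)cc(-c2cc(C[C@H](C=C)[C@@](O)(CO)Cc3ccc(OCc4ccccc4)c(OC)c3)cc(OC)c2OCc2ccccc2)c1OCc1ccccc1
A6 | alternative 3 | bis[(E)-2-substituted cinnamyl alcohol] with the C4 centre and C5 silyl ether in place | COc1cc(C[C@H](CO[Si](C)(C)C(C)(C)C)/C(CO)=C\c2ccc(OCc3ccccc3)c(OC)c2)cc(-c2cc(C[C@H](CO[Si](C)(C)C(C)(C)C)/C(CO)=C\c3ccc(OCc4ccccc4)c(OC)c3)cc(OC)c2OCc2ccccc2)c1OCc1ccccc1
A7 | alternative 3 | bis(epoxy alcohol) with the C3 oxygen in its final configuration | COc1cc(C[C@H](CO[Si](C)(C)C(C)(C)C)[C@]2(CO)O[C@@H]2c2ccc(OCc3ccccc3)c(OC)c2)cc(-c2cc(C[C@H](CO[Si](C)(C)C(C)(C)C)[C@]3(CO)O[C@@H]3c3ccc(OCc4ccccc4)c(OC)c3)cc(OC)c2OCc2ccccc2)c1OCc1ccccc1
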